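**Plan**

1. Retrosynthesis: the C3 ketal, the 8‑O‑acyl group and the C11=C13 methylene come off last. The C1=C10 olefin of the 10‑membered ring is then traced back to an 11‑membered cyclic α‑chloro sulfone with SO2 between C1 and C10 (ring contraction, SO2 lost).
2. The thiacycle is opened at S–C1 (thiol–ene). The chain is cut at C8–C9 (acetone aldol) and at C6–C7 plus the lactone C–O bond (imide aldol, lactonisation), leaving a C1–C6 aldehyde, a succinate imide and acetone.
3. Forward order: γ‑lactone first, then the 11‑membered thiacycle, then the 10‑membered carbocycle by sulfur extrusion; methylene, ester and ketone are unveiled afterwards.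
4. Stereochemistry: C4 from (R)‑2‑methylsuccinate; C7 and C6 from the (S)‑benzyloxazolidinone syn‑aldol (trans‑lactone); C8 from (S)‑proline; C10 and the chlorine‑bearing carbon are mixtures that the key step erases.
5. Enabling feature: C1=C10 is the only C=C in the 10‑membered ring and lies between two CH2 groups (C2, C9). C1 and C10 can therefore be the two α‑carbons of a sulfone bridge, with C3 (ketal) and C8 (silyl ether) both γ to sulfur and no β‑leaving group.

Key step: step 16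

Remark: atom numbers C1–C15 are those of the germacrane skeleton of the target (C1=C10 olefin, C3 ketone, C4 and C10 methyl‑bearing, C6–O–C12 lactone, C8 acyloxy, C11=C13 methylene). Acid 1 is taken as a purchasable building block. A stereocentre left undefined in a SMILES means the epimer mixture is used.

**Route**

Step 1
Reactants: 1 (2R)-4-tert-butoxy-2-methyl-4-oxobutanoic acid
Product: 2 tert-butyl (3R)-4-[methoxy(methyl)amino]-3-methyl-4-oxobutanoate
Conditions: MeNH(OMe)·HCl, EDC·HCl, 1-hydroxybenzotriazole (cat.), N-methylmorpholine, CH2Cl2, 0 °C → rt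
Reagents that add atoms: N,O-dimethylhydroxylamine hydrochloride CNOC.Cl
Why: Carbodiimide amidation to the Weinreb amide should leave the α‑stereocentre (C4) and the tert‑butyl ester untouched.

Step 2
Reactants: 2 tert-butyl (3R)-4-[methoxy(methyl)amino]-3-methyl-4-oxobutanoate
Product: 3 tert-butyl (3R)-3-methyl-4-oxohex-5-enoate
Conditions: CH2=CHMgBr, THF, −20 → 0 °C; poured into cold 1 M HCl
Reagents that add atoms: vinylmagnesium bromide C=C[Mg]Br
Why: Weinreb ketone synthesis: the chelated tetrahedral adduct stops at single addition and releases the vinyl ketone only on acidic work‑up, the hindered tert‑butyl ester being inert at this temperature.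

Step 3
Reactants: 3 tert-butyl (3R)-3-methyl-4-oxohex-5-enoate
Product: 4 tert-butyl (3R)-3-(2-ethenyl-1,3-dioxolan-2-yl)butanoate
Conditions: TMSOCH2CH2OTMS, TMSOTf (cat.), CH2Cl2, −78 °C; pyridine quench
Reagents that add atoms: 1,2-bis(trimethylsilyloxy)ethane C[Si](C)(C)OCCO[Si](C)(C)C
Why: Silyl‑transfer ketalisation under TMSOTf catalysis should mask the enone carbonyl (C3) at low temperature without conjugate addition or epimerisation at C4.

Step 4
Reactants: 4 tert-butyl (3R)-3-(2-ethenyl-1,3-dioxolan-2-yl)butanoate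
Product: 5 (3R)-3-(2-ethenyl-1,3-dioxolan-2-yl)butanal
Conditions: i-Bu2AlH, CH2Cl2, −78 °C; Rochelle salt
Reagents that add atoms: none
Why: Low‑temperature hydride reduction of the ester should stop at the aldehyde (C6) because the tetrahedral aluminate survives until work‑up.

Step 5
Reactants: 6 (4S)-4-benzyl-1,3-oxazolidin-2-one and 7 methyl 4-chloro-4-oxobutanoate
Product: 8 methyl 4-[(4S)-4-benzyl-2-oxo-1,3-oxazolidin-3-yl]-4-oxobutanoate
Conditions: n-BuLi, THF, −78 °C; then 7, −78 → 0 °C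
Reagents that add atoms: none
Why: N‑acylation of the lithiated oxazolidinone by the acid chloride is the standard entry to the aldol imide.

Step 6
Reactants: 8 methyl 4-[(4S)-4-benzyl-2-oxo-1,3-oxazolidin-3-yl]-4-oxobutanoate and 5 (3R)-3-(2-ethenyl-1,3-dioxolan-2-yl)butanal
Product: 10 (4S)-4-benzyl-3-{[(2R,3S)-2-[(2R)-2-(2-ethenyl-1,3-dioxolan-2-yl)propyl]-5-oxooxolan-3-yl]carbonyl}-1,3-oxazolidin-2-one, via syn-aldol adduct 9 (not isolated)
Conditions: Bu2BOTf, i-Pr2NEt, CH2Cl2, 0 °C; 5, −78 → 0 °C; pH 7 buffer, MeOH, H2O2; then pyridinium p-toluenesulfonate (cat.), CH2Cl2, rt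
Reagents that add atoms: none
Why: Evans syn‑aldol: the (Z)‑boron enolate formed at the imide α‑CH2 reacts through a Zimmerman–Traxler chair on the face away from the benzyl group, setting C7 and C6 syn, and the γ‑hydroxy ester then lactonises to the trans‑disubstituted γ‑lactone.

Step 7
Reactants: 10 (4S)-4-benzyl-3-{[(2R,3S)-2-[(2R)-2-(2-ethenyl-1,3-dioxolan-2-yl)propyl]-5-oxooxolan-3-yl]carbonyl}-1,3-oxazolidin-2-one
Product: 11 (2R,3S)-2-[(2R)-2-(2-ethenyl-1,3-dioxolan-2-yl)propyl]-5-oxooxolane-3-carboxylic acid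
Conditions: LiOH, H2O2, THF/H2O, 0 °C; Na2SO3; 1 M HCl to pH 2–3
Reagents that add atoms: hydrogen peroxide OO
Why: Hydroperoxide attacks the exocyclic imide carbonyl selectively (auxiliary cleavage), and acidification re‑closes any opened lactone.

Step 8
Reactants: 11 (2R,3S)-2-[(2R)-2-(2-ethenyl-1,3-dioxolan-2-yl)propyl]-5-oxooxolane-3-carboxylic acid
Product: 13 (2R,3S)-2-[(2R)-2-(2-ethenyl-1,3-dioxolan-2-yl)propyl]-5-oxooxolane-3-carbaldehyde, via acid chloride 12 (not isolated)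
Conditions: 1-chloro-N,N,2-trimethylprop-1-en-1-amine, CH2Cl2, 0 °C → rt; then LiAlH(Ot-Bu)3, THF, −78 °C
Reagents that add atoms: none
Why: Acid‑chloride formation under neutral conditions (Ghosez reagent) followed by partial reduction with the hindered alkoxyaluminium hydride should give the C8 aldehyde without touching lactone or ketal and without a free alkoxide that could shift the lactone.

Step 9
Reactants: 13 (2R,3S)-2-[(2R)-2-(2-ethenyl-1,3-dioxolan-2-yl)propyl]-5-oxooxolane-3-carbaldehyde and 14 acetone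
Product: 15 (4R,5R)-5-[(2R)-2-(2-ethenyl-1,3-dioxolan-2-yl)propyl]-4-[(1R)-1-hydroxy-3-oxobutyl]oxolan-2-one
Conditions: (S)-proline (30 mol %), acetone/DMSO, rt
Reagents that add atoms: none
Why: Proline‑catalysed enamine aldol of acetone: the carboxylic acid of the catalyst directs the aldehyde so that the enamine attacks one face, setting C8 (R) under catalyst control as for other α‑branched aldehydes.

Step 10
Reactants: 15 (4R,5R)-5-[(2R)-2-(2-ethenyl-1,3-dioxolan-2-yl)propyl]-4-[(1R)-1-hydroxy-3-oxobutyl]oxolan-2-one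
Product: 16 (4S,5R)-4-[(1R)-1-{[tert-butyl(dimethyl)silyl]oxy}-3-oxobutyl]-5-[(2R)-2-(2-ethenyl-1,3-dioxolan-2-yl)propyl]oxolan-2-one
Conditions: TBSCl, imidazole, DMF, rt
Reagents that add atoms: tert-butyl(chloro)dimethylsilane CC(C)(C)[Si](C)(C)Cl
Why: Silylation of the secondary 8‑OH blocks retro‑aldol, elimination and lactone migration and keeps this oxygen distinct from the lactone oxygen.

Step 11
Reactants: 16 (4S,5R)-4-[(1R)-1-{[tert-butyl(dimethyl)silyl]oxy}-3-oxobutyl]-5-[(2R)-2-(2-ethenyl-1,3-dioxolan-2-yl)propyl]oxolan-2-one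
Product: 17 (4S,5R)-4-[(1R,3RS)-1-{[tert-butyl(dimethyl)silyl]oxy}-3-hydroxybutyl]-5-[(2R)-2-(2-ethenyl-1,3-dioxolan-2-yl)propyl]oxolan-2-one
Conditions: NaBH4, MeOH, −40 °C
Reagents that add atoms: none
Why: Borohydride reduces the methyl ketone in preference to the lactone, and both C10 epimers are acceptable because C10 becomes sp2 in the key step.

Step 12
Reactants: 17 (4S,5R)-4-[(1R,3RS)-1-{[tert-butyl(dimethyl)silyl]oxy}-3-hydroxybutyl]-5-[(2R)-2-(2-ethenyl-1,3-dioxolan-2-yl)propyl]oxolan-2-one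
Product: 18 (4S,5R)-4-[(1R,3RS)-3-(acetylsulfanyl)-1-{[tert-butyl(dimethyl)silyl]oxy}butyl]-5-[(2R)-2-(2-ethenyl-1,3-dioxolan-2-yl)propyl]oxolan-2-one
Conditions: PPh3, diisopropyl azodicarboxylate, AcSH, THF, 0 °C → rt, dark
Reagents that add atoms: thioacetic acid CC(=O)S
Why: Mitsunobu thioesterification replaces the secondary 10‑OH by sulfur with inversion under neutral conditions.

Step 13
Reactants: 18 (4S,5R)-4-[(1R,3RS)-3-(acetylsulfanyl)-1-{[tert-butyl(dimethyl)silyl]oxy}butyl]-5-[(2R)-2-(2-ethenyl-1,3-dioxolan-2-yl)propyl]oxolan-2-one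
Product: 19 (4S,5R)-4-[(1R,3RS)-1-{[tert-butyl(dimethyl)silyl]oxy}-3-sulfanylbutyl]-5-[(2R)-2-(2-ethenyl-1,3-dioxolan-2-yl)propyl]oxolan-2-one
Conditions: N2H4·AcOH, degassed DMF, rt
Reagents that add atoms: none
Why: Hydrazinolysis removes the S‑acetyl group far faster than it attacks the γ‑lactone.

Step 14
Reactants: 19 (4S,5R)-4-[(1R,3RS)-1-{[tert-butyl(dimethyl)silyl]oxy}-3-sulfanylbutyl]-5-[(2R)-2-(2-ethenyl-1,3-dioxolan-2-yl)propyl]oxolan-2-one
Product: 20 cyclic sulfide (11-membered ring S–C1–C2–C3(ethylene ketal)–C4–C5–C6–C7–C8(OTBS)–C9–C10; trans-fused C6/C7 γ-lactone; 4R 6R 7S 8R; C10 epimers)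
Conditions: 2,2-dimethoxy-2-phenylacetophenone (cat.), hν (365 nm), degassed EtOAc, about 1 mM, rt
Reagents that add atoms: none
Why: Radical thiol–ene macrocyclisation: the thiyl radical adds anti‑Markovnikov to the terminal vinyl group, forming S–C1 and the 11‑membered ring under high dilution.

Step 15
Reactants: 20 cyclic sulfide (11-membered ring; S between C1 and C10)
Product: 22 α-chloro sulfone of 20 (S,S-dioxide; chlorine on C1 or C10; C1 isomer drawn), via α-chloro sulfide 21 (not isolated)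
Conditions: N-chlorosuccinimide, CH2Cl2, 0 °C; then mCPBA, NaHCO3, CH2Cl2, 0 °C → rt
Reagents that add atoms: N-chlorosuccinimide O=C1CCC(=O)N1Cl; 3-chloroperoxybenzoic acid OOC(=O)c1cccc(Cl)c1
Why: α‑Chlorination of the sulfide through the chlorosulfonium salt (Pummerer‑type) followed by S‑oxidation gives the sulfone with its leaving group, and either regio‑ or stereoisomer is usable because there is no other olefin to epoxidise.

Step 16
Reactants: 22 α-chloro sulfone of 20
Product: 24 (1(10)Z,4R,6R,7S,8R)-8-{[tert-butyl(dimethyl)silyl]oxy}-3,3-(ethylenedioxy)-13-norgermacr-1(10)-en-12,6-olide, via episulfone 23 (not isolated)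
Conditions: KOt-Bu, THF, −78 → 0 °C; aqueous citric acid work-up
Reagents that add atoms: none
Why: Ramberg–Bäcklund reaction: tert‑butoxide removes the α‑proton on the non‑chlorinated side of the sulfone and the carbanion displaces chloride from the other α‑carbon in a 1,3‑elimination, giving thiirane 1,1‑dioxide 23, which loses SO2 in a stereospecific cheletropic step. The closest known reaction type is the Ramberg–Bäcklund ring contraction of medium‑ring α‑halo sulfones to cycloalkenes, trisubstituted ones included. The only ring closed is the transient three‑membered episulfone (3‑exo‑tet); the 10‑membered carbocycle arises from the 11‑membered thiacycle when sulfur is excised and C1 becomes bonded to C10. No stereocentre is created: the C10 centre, the chlorine‑bearing centre and both chlorination regioisomers are erased, so the whole isomer mixture converges on one olefin. The selectivity needed is the Z geometry, which should follow from the cis‑fused episulfone (a trans‑fused one would force an E double bond into the lactone‑fused 10‑membered ring) and from the equilibrating sulfonyl carbanion that lets every isomer reach it. Enolisation of the lactone at C11 is reversible and harmless because no electrophile is present, and the oxygens at C3 and C8 are γ to sulfur and cannot leave by β‑elimination.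

Step 17
Reactants: 24 (1(10)Z,4R,6R,7S,8R)-8-{[tert-butyl(dimethyl)silyl]oxy}-3,3-(ethylenedioxy)-13-norgermacr-1(10)-en-12,6-olide
Product: 25 (1(10)Z,4R,6R,7S,8R)-8-{[tert-butyl(dimethyl)silyl]oxy}-13-(dimethylamino)-3,3-(ethylenedioxy)germacr-1(10)-en-12,6-olide (C11 epimers)
Conditions: LiN(i-Pr)2, THF, −78 °C; then CH2=NMe2+ I−, −78 °C → rt
Reagents that add atoms: N,N-dimethylmethyleneiminium iodide C=[N+](C)C.[I-]
Why: Mannich reaction of the lactone enolate with Eschenmoser's salt: C11 is the only acidic position now that C3 is a ketal and sulfur is gone.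

Step 18
Reactants: 25 (1(10)Z,4R,6R,7S,8R)-8-{[tert-butyl(dimethyl)silyl]oxy}-13-(dimethylamino)-3,3-(ethylenedioxy)germacr-1(10)-en-12,6-olide
Product: 27 (1(10)Z,4R,6R,7S,8R)-8-{[tert-butyl(dimethyl)silyl]oxy}-3,3-(ethylenedioxy)germacra-1(10),11(13)-dien-12,6-olide, via trimethylammonium iodide 26 (not isolated)
Conditions: MeI, MeOH, rt; then NaHCO3, H2O/EtOAc, rt
Reagents that add atoms: none
Why: N‑Quaternisation and E1cB elimination of trimethylamine give the exocyclic C11=C13 methylene, the only alkene the β‑amino lactone can form.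

Step 19
Reactants: 27 (1(10)Z,4R,6R,7S,8R)-8-{[tert-butyl(dimethyl)silyl]oxy}-3,3-(ethylenedioxy)germacra-1(10),11(13)-dien-12,6-olide
Product: 28 (1(10)Z,4R,6R,7R,8R)-3,3-(ethylenedioxy)-8-hydroxygermacra-1(10),11(13)-dien-12,6-olide (same spatial arrangement as 27; the C7 descriptor changes with the free 8-OH)
Conditions: HF·pyridine, pyridine, THF, 0 °C → rt
Reagents that add atoms: none
Why: Buffered fluoride desilylation frees the 8‑OH without adding to the methylene lactone or opening the ketal.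

Step 20
Reactants: 29 tert-butyl acrylate and 30 acetaldehyde
Product: 31 tert-butyl 3-hydroxy-2-methylidenebutanoate (racemic)
Conditions: DABCO, neat, rt
Reagents that add atoms: none
Why: Morita–Baylis–Hillman reaction joins the acrylate α‑carbon to acetaldehyde.

Step 21
Reactants: 31 tert-butyl 3-hydroxy-2-methylidenebutanoate
Product: 33 tert-butyl (2E)-2-(acetoxymethyl)but-2-enoate, via secondary acetate 32 (not isolated)
Conditions: Ac2O, Et3N, 4-(dimethylamino)pyridine (cat.), CH2Cl2, 0 °C; then DABCO (cat.), THF, reflux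
Reagents that add atoms: acetic anhydride CC(=O)OC(C)=O
Why: Acetylation and then amine‑catalysed double SN2′ transposition move the acetate to the primary position, giving the thermodynamically preferred trisubstituted (E)‑enoate.

Step 22
Reactants: 33 tert-butyl (2E)-2-(acetoxymethyl)but-2-enoate
Product: 34 (2E)-2-(acetoxymethyl)but-2-enoic acid
Conditions: CF3CO2H, CH2Cl2, 0 °C → rt
Reagents that add atoms: none
Why: Acidolysis of the tert‑butyl ester frees the acid without touching the acetate.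

Step 23
Reactants: 28 (1(10)Z,4R,6R,7R,8R)-3,3-(ethylenedioxy)-8-hydroxygermacra-1(10),11(13)-dien-12,6-olide and 34 (2E)-2-(acetoxymethyl)but-2-enoic acid
Product: 36 (1(10)Z,4R,6R,7S,8R)-8-{[(2E)-2-(acetoxymethyl)but-2-enoyl]oxy}-3,3-(ethylenedioxy)germacra-1(10),11(13)-dien-12,6-olide, via mixed anhydride 35 (not isolated)
Conditions: 2,4,6-trichlorobenzoyl chloride, Et3N, toluene, rt; then 28, 4-(dimethylamino)pyridine, rt
Reagents that add atoms: none
Why: Yamaguchi esterification acylates the hindered secondary 8‑OH with retention at C8.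

Step 24
Reactants: 36 (1(10)Z,4R,6R,7S,8R)-8-{[(2E)-2-(acetoxymethyl)but-2-enoyl]oxy}-3,3-(ethylenedioxy)germacra-1(10),11(13)-dien-12,6-olide
Product: 37 (1(10)Z,4R,6R,7S,8R)-8-{[(2E)-2-(acetoxymethyl)but-2-enoyl]oxy}-3-oxogermacra-1(10),11(13)-dien-12,6-olide (CNP0265140.1)
Conditions: pyridinium p-toluenesulfonate (cat.), acetone/H2O, 50 °C
Reagents that add atoms: water O
Why: Mild acid‑catalysed ketal hydrolysis releases the C3 ketone as the β,γ‑enone, which a 10‑membered ring holds out of conjugation, and leaves the esters and the methylene lactone intact.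

**Compound list**

1 | (2R)-4-tert-butoxy-2-methyl-4-oxobutanoic acid | C[C@H](CC(=O)OC(C)(C)C)C(=O)O | starting material
2 | tert-butyl (3R)-4-[methoxy(methyl)amino]-3-methyl-4-oxobutanoate | C[C@H](CC(=O)OC(C)(C)C)C(=O)N(C)OC | intermediate
3 | tert-butyl (3R)-3-methyl-4-oxohex-5-enoate | C[C@H](CC(=O)OC(C)(C)C)C(=O)C=C | intermediate
4 | tert-butyl (3R)-3-(2-ethenyl-1,3-dioxolan-2-yl)butanoate | C[C@H](CC(=O)OC(C)(C)C)C1(C=C)OCCO1 | intermediate
5 | (3R)-3-(2-ethenyl-1,3-dioxolan-2-yl)butanal | C[C@H](CC=O)C1(C=C)OCCO1 | intermediate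
6 | (4S)-4-benzyl-1,3-oxazolidin-2-one | O=C1N[C@@H](Cc2ccccc2)CO1 | starting material
7 | methyl 4-chloro-4-oxobutanoate | COC(=O)CCC(Cl)=O | starting material
8 | methyl 4-[(4S)-4-benzyl-2-oxo-1,3-oxazolidin-3-yl]-4-oxobutanoate | COC(=O)CCC(=O)N1[C@@H](Cc2ccccc2)COC1=O | intermediate
9 | methyl (3S,4R,6R)-3-{[(4S)-4-benzyl-2-oxo-1,3-oxazolidin-3-yl]carbonyl}-6-(2-ethenyl-1,3-dioxolan-2-yl)-4-hydroxyheptanoate (syn-aldol adduct) | COC(=O)C[C@H](C(=O)N1[C@@H](Cc2ccccc2)COC1=O)[C@H](O)C[C@@H](C)C3(C=C)OCCO3 | intermediate (not isolated)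
10 | (4S)-4-benzyl-3-{[(2R,3S)-2-[(2R)-2-(2-ethenyl-1,3-dioxolan-2-yl)propyl]-5-oxooxolan-3-yl]carbonyl}-1,3-oxazolidin-2-one | O=C1C[C@H](C(=O)N2[C@@H](Cc3ccccc3)COC2=O)[C@@H](C[C@@H](C)C4(C=C)OCCO4)O1 | intermediate
11 | (2R,3S)-2-[(2R)-2-(2-ethenyl-1,3-dioxolan-2-yl)propyl]-5-oxooxolane-3-carboxylic acid | O=C1C[C@H](C(=O)O)[C@@H](C[C@@H](C)C2(C=C)OCCO2)O1 | intermediate
12 | (2R,3S)-2-[(2R)-2-(2-ethenyl-1,3-dioxolan-2-yl)propyl]-5-oxooxolane-3-carbonyl chloride | O=C1C[C@H](C(Cl)=O)[C@@H](C[C@@H](C)C2(C=C)OCCO2)O1 | intermediate (not isolated)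
13 | (2R,3S)-2-[(2R)-2-(2-ethenyl-1,3-dioxolan-2-yl)propyl]-5-oxooxolane-3-carbaldehyde | O=C1C[C@H](C=O)[C@@H](C[C@@H](C)C2(C=C)OCCO2)O1 | intermediate
14 | acetone | CC(C)=O | starting material
15 | (4R,5R)-5-[(2R)-2-(2-ethenyl-1,3-dioxolan-2-yl)propyl]-4-[(1R)-1-hydroxy-3-oxobutyl]oxolan-2-one | O=C1C[C@H]([C@H](O)CC(C)=O)[C@@H](C[C@@H](C)C2(C=C)OCCO2)O1 | intermediate
16 | (4S,5R)-4-[(1R)-1-{[tert-butyl(dimethyl)silyl]oxy}-3-oxobutyl]-5-[(2R)-2-(2-ethenyl-1,3-dioxolan-2-yl)propyl]oxolan-2-one | O=C1C[C@H]([C@H](O[Si](C)(C)C(C)(C)C)CC(C)=O)[C@@H](C[C@@H](C)C2(C=C)OCCO2)O1 | intermediate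
17 | (4S,5R)-4-[(1R,3RS)-1-{[tert-butyl(dimethyl)silyl]oxy}-3-hydroxybutyl]-5-[(2R)-2-(2-ethenyl-1,3-dioxolan-2-yl)propyl]oxolan-2-one | O=C1C[C@H]([C@H](O[Si](C)(C)C(C)(C)C)CC(C)O)[C@@H](C[C@@H](C)C2(C=C)OCCO2)O1 | intermediate
18 | (4S,5R)-4-[(1R,3RS)-3-(acetylsulfanyl)-1-{[tert-butyl(dimethyl)silyl]oxy}butyl]-5-[(2R)-2-(2-ethenyl-1,3-dioxolan-2-yl)propyl]oxolan-2-one | O=C1C[C@H]([C@H](O[Si](C)(C)C(C)(C)C)CC(C)SC(C)=O)[C@@H](C[C@@H](C)C2(C=C)OCCO2)O1 | intermediate
19 | (4S,5R)-4-[(1R,3RS)-1-{[tert-butyl(dimethyl)silyl]oxy}-3-sulfanylbutyl]-5-[(2R)-2-(2-ethenyl-1,3-dioxolan-2-yl)propyl]oxolan-2-one | O=C1C[C@H]([C@H](O[Si](C)(C)C(C)(C)C)CC(C)S)[C@@H](C[C@@H](C)C2(C=C)OCCO2)O1 | intermediate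
20 | cyclic sulfide: 11-membered ring S–C1–C2–C3(ethylene ketal)–C4(Me)–C5–C6–C7–C8(OTBS)–C9–C10(Me), trans-fused C6/C7 γ-lactone; 4R,6R,7S,8R; C10 epimers | O=C1C[C@@H]2[C@H](O[Si](C)(C)C(C)(C)C)CC(C)SCCC3(OCCO3)[C@H](C)C[C@H]2O1 | intermediate
21 | α-chloro sulfide of 20 (chlorine on C1 drawn; C10 isomer also expected) | O=C1C[C@@H]2[C@H](O[Si](C)(C)C(C)(C)C)CC(C)SC(Cl)CC3(OCCO3)[C@H](C)C[C@H]2O1 | intermediate (not isolated)
22 | α-chloro sulfone of 20 (S,S-dioxide; chlorine on C1 drawn) | O=C1C[C@@H]2[C@H](O[Si](C)(C)C(C)(C)C)CC(C)S(=O)(=O)C(Cl)CC3(OCCO3)[C@H](C)C[C@H]2O1 | intermediate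
23 | cis-fused thiirane 1,1-dioxide spanning C1 and C10 of the 10-membered ring (episulfone) | O=C1C[C@@H]2[C@H](O[Si](C)(C)C(C)(C)C)CC4(C)C(S4(=O)=O)CC3(OCCO3)[C@H](C)C[C@H]2O1 | intermediate (not isolated)
24 | (1(10)Z,4R,6R,7S,8R)-8-{[tert-butyl(dimethyl)silyl]oxy}-3,3-(ethylenedioxy)-13-norgermacr-1(10)-en-12,6-olide | O=C1C[C@@H]2[C@H](O[Si](C)(C)C(C)(C)C)C/C(C)=C\CC3(OCCO3)[C@H](C)C[C@H]2O1 | intermediate
25 | (1(10)Z,4R,6R,7S,8R)-8-{[tert-butyl(dimethyl)silyl]oxy}-13-(dimethylamino)-3,3-(ethylenedioxy)germacr-1(10)-en-12,6-olide (C11 epimers) | O=C1C(CN(C)C)[C@@H]2[C@H](O[Si](C)(C)C(C)(C)C)C/C(C)=C\CC3(OCCO3)[C@H](C)C[C@H]2O1 | intermediate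
26 | N-methyl ammonium iodide of 25 | O=C1C(C[N+](C)(C)C)[C@@H]2[C@H](O[Si](C)(C)C(C)(C)C)C/C(C)=C\CC3(OCCO3)[C@H](C)C[C@H]2O1.[I-] | intermediate (not isolated)
27 | (1(10)Z,4R,6R,7S,8R)-8-{[tert-butyl(dimethyl)silyl]oxy}-3,3-(ethylenedioxy)germacra-1(10),11(13)-dien-12,6-olide | O=C1C(=C)[C@@H]2[C@H](O[Si](C)(C)C(C)(C)C)C/C(C)=C\CC3(OCCO3)[C@H](C)C[C@H]2O1 | intermediate
28 | (1(10)Z,4R,6R,7R,8R)-3,3-(ethylenedioxy)-8-hydroxygermacra-1(10),11(13)-dien-12,6-olide | O=C1C(=C)[C@@H]2[C@H](O)C/C(C)=C\CC3(OCCO3)[C@H](C)C[C@H]2O1 | intermediate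
29 | tert-butyl acrylate | C=CC(=O)OC(C)(C)C | starting material
30 | acetaldehyde | CC=O | starting material
31 | tert-butyl 3-hydroxy-2-methylidenebutanoate (racemic) | CC(O)C(=C)C(=O)OC(C)(C)C | intermediate
32 | tert-butyl 3-acetoxy-2-methylidenebutanoate | CC(OC(C)=O)C(=C)C(=O)OC(C)(C)C | intermediate (not isolated)
33 | tert-butyl (2E)-2-(acetoxymethyl)but-2-enoate | CC(C)(C)OC(=O)/C(=C/C)COC(C)=O | intermediate
34 | (2E)-2-(acetoxymethyl)but-2-enoic acid | OC(=O)/C(=C/C)COC(C)=O | intermediate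
35 | (2E)-2-(acetoxymethyl)but-2-enoic 2,4,6-trichlorobenzoic anhydride | O=C(OC(=O)/C(=C/C)COC(C)=O)c1c(Cl)cc(Cl)cc1Cl | intermediate (not isolated)
36 | (1(10)Z,4R,6R,7S,8R)-8-{[(2E)-2-(acetoxymethyl)but-2-enoyl]oxy}-3,3-(ethylenedioxy)germacra-1(10),11(13)-dien-12,6-olide | O=C1C(=C)[C@@H]2[C@H](OC(=O)/C(=C/C)COC(C)=O)C/C(C)=C\CC3(OCCO3)[C@H](C)C[C@H]2O1 | intermediate
37 | (1(10)Z,4R,6R,7S,8R)-8-{[(2E)-2-(acetoxymethyl)but-2-enoyl]oxy}-3-oxogermacra-1(10),11(13)-dien-12,6-olide (CNP0265140.1) | C=C1C(=O)O[C@@H]2C[C@@H](C)C(=O)C/C=C(/C)C[C@@H](OC(=O)/C(=C/C)COC(C)=O)[C@@H]12 | target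

**Count**

Total steps: 24. Longest linear sequence: 20 steps (steps 1–4, 6–19, 23, 24).

**Steps most likely to fail, with fallbacks**

Step 16 (ring contraction). What may go wrong: the 1,3‑elimination may run through the trans‑fused episulfone, or the sulfonyl carbanion may equilibrate unfavourably, so that the olefin forms with the E geometry or as a mixture; tert‑butoxide may also open the lactone. Fallback: it sets out from 22. The elimination is run as before and the (1(10)E) isomer of 24 F1 is carried on. Epoxidation with mCPBA (CH2Cl2, NaHCO3) gives the 1,10‑epoxide F2. Ring opening at C1 with LiPPh2 (THF, −78 → 0 °C), P‑methylation with MeI and syn‑elimination of the betaine invert the olefin stereospecifically and return to 24.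

Step 14 (thiol–ene macrocyclisation). What may go wrong: intermolecular thiol–ene addition and disulfide formation may outrun closure of the 11‑membered ring, and thiyl addition is reversible. Fallback: it sets out from 18. Hydroboration of the vinyl group with 9‑BBN and oxidation with NaBO3 give the primary alcohol F3. MsCl and Et3N give the methanesulfonate F4. K2CO3 in MeOH at high dilution removes the S‑acetyl group and the thiolate closes the ring by SN2 at C1; acidic work‑up re‑closes the lactone and gives 20.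

Step 9 (acetone aldol). What may go wrong: the Felkin–Anh preference of the α‑stereocentre C7 may oppose the catalyst, giving poor facial selectivity at C8; enamine formation from 13 may epimerise C7; the new 8‑OH may take over the lactone by acyl migration. Fallback: it sets out from acid chloride 12 (made as in step 8). Negishi acylation with [2-(4-methoxybenzyloxy)propyl]zinc iodide and Pd(PPh3)4 (cat.) in THF gives the ketone F5. Corey–Bakshi–Shibata reduction with the (S)‑methyl oxazaborolidine and catecholborane at −78 °C sets C8 by reagent control (the branched C7 acts as the large group) and gives the alcohol F6. TBSCl and imidazole give the silyl ether F7. DDQ in wet CH2Cl2 removes the 4‑methoxybenzyl group and returns to 17.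

**Further compounds**

F1 | step 16 | (1(10)E,4R,6R,7S,8R)-8-{[tert-butyl(dimethyl)silyl]oxy}-3,3-(ethylenedioxy)-13-norgermacr-1(10)-en-12,6-olide | O=C1C[C@@H]2[C@H](O[Si](C)(C)C(C)(C)C)C/C(C)=C/CC3(OCCO3)[C@H](C)C[C@H]2O1
F2 | step 16 | trans-1,10-epoxide of F1 (either face) | O=C1C[C@@H]2[C@H](O[Si](C)(C)C(C)(C)C)CC4(C)OC4CC3(OCCO3)[C@H](C)C[C@H]2O1
F3 | step 14 | (4S,5R)-4-[(1R,3RS)-3-(acetylsulfanyl)-1-{[tert-butyl(dimethyl)silyl]oxy}butyl]-5-{(2R)-2-[2-(2-hydroxyethyl)-1,3-dioxolan-2-yl]propyl}oxolan-2-one | O=C1C[C@H]([C@H](O[Si](C)(C)C(C)(C)C)CC(C)SC(C)=O)[C@@H](C[C@@H](C)C2(CCO)OCCO2)O1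
F4 | step 14 | methanesulfonate of F3 | O=C1C[C@H]([C@H](O[Si](C)(C)C(C)(C)C)CC(C)SC(C)=O)[C@@H](C[C@@H](C)C2(CCOS(C)(=O)=O)OCCO2)O1
F5 | step 9 | (4S,5R)-5-[(2R)-2-(2-ethenyl-1,3-dioxolan-2-yl)propyl]-4-{(3RS)-3-[(4-methoxyphenyl)methoxy]butanoyl}oxolan-2-one | O=C1C[C@H](C(=O)CC(C)OCc2ccc(OC)cc2)[C@@H](C[C@@H](C)C3(C=C)OCCO3)O1
F6 | step 9 | (4R,5R)-5-[(2R)-2-(2-ethenyl-1,3-dioxolan-2-yl)propyl]-4-{(1R,3RS)-1-hydroxy-3-[(4-methoxyphenyl)methoxy]butyl}oxolan-2-one | O=C1C[C@H]([C@H](O)CC(C)OCc2ccc(OC)cc2)[C@@H](C[C@@H](C)C3(C=C)OCCO3)O1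
F7 | step 9 | (4S,5R)-4-{(1R,3RS)-1-{[tert-butyl(dimethyl)silyl]oxy}-3-[(4-methoxyphenyl)methoxy]butyl}-5-[(2R)-2-(2-ethenyl-1,3-dioxolan-2-yl)propyl]oxolan-2-one | O=C1C[C@H]([C@H](O[Si](C)(C)C(C)(C)C)CC(C)OCc2ccc(OC)cc2)[C@@H](C[C@@H](C)C3(C=C)OCCO3)O1
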